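**Plan**

- The retrosynthesis first undoes three oxygen adjustments (5-OMe to 5-OH, the 7-O-methyl group, two methoxymethyl groups). It then cuts ring C at O1–C8a, C4–C4a and O1–C2.
- The feature that allows this: O1–C8a and C4–C4a are neighbouring bonds on ring A, and C5 to C8 can carry the mirror-symmetric pattern OMe, OCH2OMe, OCH2OMe, OMe. Ring A therefore enters as a symmetric aryne, and the direction of addition does not matter.
- The partner is a 3-aryl-2,3-dimethoxyacrylic acid that supplies ring B, C2, C3, C4, O1 and the carbonyl oxygen.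
- Forward: ring A is fully oxygenated from 2,5-dimethoxyphenol and converted into a 2-silylaryl triflate (six steps). The ring B acid is built from methyl 3,5-dihydroxy-4-methoxybenzoate and methyl methoxyacetate (four steps). Ring C closes in the coupling, and three steps adjust the oxygens.
- The target has no stereocentre. The only stereochemical element on the way, the enol ether geometry, is erased in the ring closure. C5 is told from C8 by chelation to C4=O, and C7 from C6 by the acidity of the 7-hydroxyl.

Key step: step 11

Remark: the enol ether of the acrylate ester and acid is drawn E; the geometry is not relied upon, because ring closure erases it, so the Z isomer or a mixture would serve equally.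
Remark: where a phenol, acid or β-keto ester reacts as its salt, the salt carries the number of the neutral compound; the silylphenol of step 6 and the acylphenol of step 11 are drawn neutral although they exist only as lithium and cesium phenolates.

**Route**

Step 1
Reactants: 1 2,5-dimethoxyphenol
Product: 2 1,4-dimethoxy-2-(methoxymethoxy)benzene
Conditions: NaH, MOMCl, THF/DMF, 0 °C to rt
Reagents that add atoms: chloromethyl methyl ether (MOMCl), COCCl
Why: Williamson-type O-alkylation of the sodium phenoxide by the reactive α-chloro ether gives the methoxymethyl acetal, which masks the phenol and supplies the stronger director for the next metalation.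

Step 2
Reactants: 2 1,4-dimethoxy-2-(methoxymethoxy)benzene
Product: 5 3,6-dimethoxy-2-(methoxymethoxy)phenol, via aryllithium 3 (not isolated), via dimethyl arylboronate 4 (not isolated)
Conditions: n-BuLi, THF, 0 °C; B(OMe)3, −78 °C to rt; 30% H2O2, 0 °C to rt
Reagents that add atoms: hydrogen peroxide, OO (the new oxygen of 5); n-butyllithium, [Li]CCCC, and trimethyl borate, COB(OC)OC, leave atoms only in intermediates 3 and 4
Why: Directed ortho-metalation is expected at the single ring position lying between the OCH2OMe group and an OMe group, where both donors cooperate, and borylation–oxidation of the aryllithium turns that C–H into C–OH.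

Step 3
Reactants: 5 3,6-dimethoxy-2-(methoxymethoxy)phenol
Product: 6 1,4-dimethoxy-2,3-bis(methoxymethoxy)benzene
Conditions: NaH, MOMCl, DMF, 0 °C to rt
Reagents that add atoms: chloromethyl methyl ether (MOMCl), COCCl
Why: Williamson-type O-alkylation of the hindered phenoxide in a dipolar aprotic solvent completes a mirror-symmetric tetraoxygenated benzene, so the following metalation has only one possible site.

Step 4
Reactants: 6 1,4-dimethoxy-2,3-bis(methoxymethoxy)benzene
Product: 9 2,5-dimethoxy-3,4-bis(methoxymethoxy)phenol, via aryllithium 7 (not isolated), via dimethyl arylboronate 8 (not isolated)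
Conditions: n-BuLi, TMEDA, THF, 0 °C; B(OMe)3, −78 °C to rt; 30% H2O2, 0 °C to rt
Reagents that add atoms: hydrogen peroxide, OO (the new oxygen of 9); n-butyllithium, [Li]CCCC, and trimethyl borate, COB(OC)OC, leave atoms only in intermediates 7 and 8
Why: Methoxy-directed ortho-metalation of the kind established for 1,2,3,4-tetramethoxybenzene removes one of the two symmetry-equivalent ring hydrogens, and the same borylation–oxidation sequence installs the oxygen that will become the triflate.

Step 5
Reactants: 9 2,5-dimethoxy-3,4-bis(methoxymethoxy)phenol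
Product: 10 2-bromo-3,6-dimethoxy-4,5-bis(methoxymethoxy)phenol
Conditions: NBS (1.0 equiv), CH2Cl2, −78 to −20 °C, dark
Reagents that add atoms: N-bromosuccinimide, O=C1CCC(=O)N1Br
Why: Electrophilic aromatic bromination of the strongly activated phenol can only occur at the one unsubstituted ring carbon, ortho to the hydroxyl, and cold NBS in a dry solvent releases no acid that would cleave the acetals and limits oxidation to a quinone.

Step 6
Reactants: 10 2-bromo-3,6-dimethoxy-4,5-bis(methoxymethoxy)phenol
Product: 14 3,6-dimethoxy-4,5-bis(methoxymethoxy)-2-(trimethylsilyl)phenyl trifluoromethanesulfonate, via aryl trimethylsilyl ether 11 (not isolated), via ortho-lithiated silyl ether 12 (not isolated), via lithium 2-silylphenolate 13 (not isolated)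
Conditions: HN(SiMe3)2, THF, 65 °C, then evaporation; n-BuLi, THF, −78 °C; Tf2O, −78 to 0 °C
Reagents that add atoms: hexamethyldisilazane, C[Si](C)(C)N[Si](C)(C)C (the SiMe3 group); trifluoromethanesulfonic anhydride, O=S(=O)(OS(=O)(=O)C(F)(F)F)C(F)(F)F (the CF3SO2 group); n-butyllithium, [Li]CCCC, leaves lithium only in intermediate 12
Why: This is the standard one-flask passage from ortho-bromophenols to 2-silylaryl triflates, in which O-silylation, bromine–lithium exchange, retro-Brook 1,3-migration of silicon from oxygen to the lithiated carbon and O-triflation of the freed phenolate follow one another, the cold and brief contact with Tf2O sparing the acetals.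

Step 7
Reactants: 15 methyl 3,5-dihydroxy-4-methoxybenzoate
Product: 16 methyl 3,5-bis(benzyloxy)-4-methoxybenzoate
Conditions: BnBr, K2CO3, DMF, 60 °C
Reagents that add atoms: benzyl bromide, BrCc1ccccc1
Why: Williamson benzylation of both phenols under carbonate conditions leaves the methyl ester untouched and gives ethers that survive base, fluoride and the acid used later to remove the acetals.

Step 8
Reactants: 16 methyl 3,5-bis(benzyloxy)-4-methoxybenzoate; 17 methyl methoxyacetate
Product: 18 methyl 3-[3,5-bis(benzyloxy)-4-methoxyphenyl]-2-methoxy-3-oxopropanoate (racemic)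
Conditions: 17 (2 equiv), LiN(SiMe3)2 (3 equiv), THF, −78 °C; then 16, −78 to 0 °C; 1 M HCl quench
Reagents that add atoms: none
Why: The crossed Claisen condensation is viable because the aryl ester cannot enolise, the methoxyacetate is fully enolised beforehand so it cannot self-condense, and excess base drives the equilibrium by deprotonating the β-keto ester, whose single stereocentre is racemic and labile.

Step 9
Reactants: 18 methyl 3-[3,5-bis(benzyloxy)-4-methoxyphenyl]-2-methoxy-3-oxopropanoate
Product: 19 methyl (E)-3-[3,5-bis(benzyloxy)-4-methoxyphenyl]-2,3-dimethoxyprop-2-enoate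
Conditions: Me2SO4, Cs2CO3, DMF, 0 °C to rt
Reagents that add atoms: dimethyl sulfate, COS(=O)(=O)OC
Why: Enolate O-alkylation is favoured by a hard sulfate electrophile, a weakly coordinated cesium enolate in DMF and a carbon terminus that is already trisubstituted and hindered, so the enol methyl ether should prevail over the C-methylated keto ester.

Step 10
Reactants: 19 methyl (E)-3-[3,5-bis(benzyloxy)-4-methoxyphenyl]-2,3-dimethoxyprop-2-enoate
Product: 20 (E)-3-[3,5-bis(benzyloxy)-4-methoxyphenyl]-2,3-dimethoxyprop-2-enoic acid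
Conditions: LiOH, THF/MeOH/H2O, 40 °C; then 0.5 M HCl, 0 °C, to pH 3–4
Reagents that add atoms: lithium hydroxide, [Li+].[OH-] (oxygen of the carboxyl OH)
Why: Saponification is a standard acyl substitution, and the β-methoxyacrylate, a vinylogous carbonate, should tolerate hydroxide and a brief cold, weakly acidic work-up without enol ether hydrolysis or decarboxylation.

Step 11
Reactants: 14 3,6-dimethoxy-4,5-bis(methoxymethoxy)-2-(trimethylsilyl)phenyl trifluoromethanesulfonate; 20 (E)-3-[3,5-bis(benzyloxy)-4-methoxyphenyl]-2,3-dimethoxyprop-2-enoic acid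
Product: 24 2-[3,5-bis(benzyloxy)-4-methoxyphenyl]-3,5,8-trimethoxy-6,7-bis(methoxymethoxy)-4H-chromen-4-one, via aryne 21 (not isolated), via ortho aryl anion 22 (not isolated), via cesium 2-acylphenolate 23 (not isolated)
Conditions: CsF (5 equiv), THF, sealed tube, 125 °C; 14 in 1.5-fold excess
Reagents that add atoms: none
Why: Fluoride removes the silyl group of 14 and triflate departs to give aryne 21; the cesium carboxylate of 20 adds through oxygen (O1–C8a), and the ortho aryl anion 22, in a hot aprotic medium with only weakly acidic bifluoride as proton source, attacks its own ester carbonyl through a four-membered transition state so that the acyl group moves from oxygen to carbon (C4–C4a) and phenolate 23 results. This is the known aryne insertion into the C–O bond of a carboxylic acid, an anionic Fries-type 1,3-acyl shift, which with unsaturated acids continues in the same flask to chromanones or flavones. Ring C then closes by 6-endo-trig oxa-Michael addition of the phenolate oxygen to the β-methoxy enone carbon (O1–C2), and E1cB loss of methoxide restores the C2=C3 double bond, the way 2-hydroxyaryl β-alkoxy and β-amino enones are routinely converted into chromones. No stereocentre is formed, and the acrylate geometry is erased because C2 passes through a tetrahedral stage and ends trigonal. The one selectivity required is the direction of carboxylate addition to the aryne, and the mirror symmetry of 21 (OMe, OCH2OMe, OCH2OMe, OMe) makes both directions give the same ketone, while the two methoxy groups flanking the triple bond leave no ortho hydrogen for side reactions.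

Step 12
Reactants: 24 2-[3,5-bis(benzyloxy)-4-methoxyphenyl]-3,5,8-trimethoxy-6,7-bis(methoxymethoxy)-4H-chromen-4-one
Product: 25 2-[3,5-bis(benzyloxy)-4-methoxyphenyl]-6,7-dihydroxy-3,5,8-trimethoxy-4H-chromen-4-one
Conditions: 3 M aq. HCl, MeOH/THF, 50 °C
Reagents that add atoms: none
Why: Acid-catalysed transacetalisation in methanol cleaves both methoxymethyl ethers as dimethoxymethane, while the methyl and benzyl aryl ethers and the chromone are inert under these conditions.

Step 13
Reactants: 25 2-[3,5-bis(benzyloxy)-4-methoxyphenyl]-6,7-dihydroxy-3,5,8-trimethoxy-4H-chromen-4-one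
Product: 26 2-[3,5-bis(benzyloxy)-4-methoxyphenyl]-6-hydroxy-3,5,7,8-tetramethoxy-4H-chromen-4-one
Conditions: MeI (1.05 equiv), K2CO3 (1.0 equiv), degassed DMF, 0 °C to rt, argon
Reagents that add atoms: iodomethane, CI
Why: Site-selective Williamson methylation rests on the 7-hydroxyl being para to the C4 carbonyl through ring A and so distinctly more acidic than the 6-hydroxyl, so one equivalent of carbonate forms mainly the 7-phenoxide and one equivalent of MeI alkylates it, as in the 7-selective monoalkylation of 6,7-dihydroxycoumarins and 6,7-dihydroxyflavones, with air excluded because the diol is oxidation-prone.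

Step 14
Reactants: 26 2-[3,5-bis(benzyloxy)-4-methoxyphenyl]-6-hydroxy-3,5,7,8-tetramethoxy-4H-chromen-4-one
Product: 27 5,6-dihydroxy-2-(3,5-dihydroxy-4-methoxyphenyl)-3,7,8-trimethoxy-4H-chromen-4-one (5,6,3',5'-tetrahydroxy-3,7,8,4'-tetramethoxyflavone)
Conditions: BCl3 (excess), C6HMe5, CH2Cl2, −78 to 0 °C; then aq. HCl, rt
Reagents that add atoms: none
Why: Lewis-acid ether cleavage with BCl3 removes both benzyl groups at low temperature, pentamethylbenzene trapping the benzyl cations in a Friedel–Crafts sense, and on warming cleaves only the methyl ether at C5, whose oxygen forms a six-membered boron chelate with the C4 carbonyl, while the non-chelated 7-, 8- and 4'-methyl ethers and the less readily cleaved 3-methyl ether should remain.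

**Compound list**

1 | 2,5-dimethoxyphenol | COc1ccc(OC)c(O)c1 | starting material
2 | 1,4-dimethoxy-2-(methoxymethoxy)benzene | COCOc1cc(OC)ccc1OC | intermediate
3 | [3,6-dimethoxy-2-(methoxymethoxy)phenyl]lithium (not isolated) | [Li]c1c(OC)ccc(OC)c1OCOC | intermediate
4 | dimethyl [3,6-dimethoxy-2-(methoxymethoxy)phenyl]boronate (not isolated) | COB(OC)c1c(OC)ccc(OC)c1OCOC | intermediate
5 | 3,6-dimethoxy-2-(methoxymethoxy)phenol | Oc1c(OC)ccc(OC)c1OCOC | intermediate
6 | 1,4-dimethoxy-2,3-bis(methoxymethoxy)benzene | COCOc1c(OC)ccc(OC)c1OCOC | intermediate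
7 | [2,5-dimethoxy-3,4-bis(methoxymethoxy)phenyl]lithium (not isolated) | [Li]c1cc(OC)c(OCOC)c(OCOC)c1OC | intermediate
8 | dimethyl [2,5-dimethoxy-3,4-bis(methoxymethoxy)phenyl]boronate (not isolated) | COB(OC)c1cc(OC)c(OCOC)c(OCOC)c1OC | intermediate
9 | 2,5-dimethoxy-3,4-bis(methoxymethoxy)phenol | Oc1cc(OC)c(OCOC)c(OCOC)c1OC | intermediate
10 | 2-bromo-3,6-dimethoxy-4,5-bis(methoxymethoxy)phenol | Oc1c(Br)c(OC)c(OCOC)c(OCOC)c1OC | intermediate
11 | [2-bromo-3,6-dimethoxy-4,5-bis(methoxymethoxy)phenoxy]trimethylsilane (not isolated) | C[Si](C)(C)Oc1c(Br)c(OC)c(OCOC)c(OCOC)c1OC | intermediate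
12 | {3,6-dimethoxy-4,5-bis(methoxymethoxy)-2-[(trimethylsilyl)oxy]phenyl}lithium (not isolated) | [Li]c1c(O[Si](C)(C)C)c(OC)c(OCOC)c(OCOC)c1OC | intermediate
13 | 3,6-dimethoxy-4,5-bis(methoxymethoxy)-2-(trimethylsilyl)phenol, formed as its lithium phenolate (not isolated) | Oc1c([Si](C)(C)C)c(OC)c(OCOC)c(OCOC)c1OC | intermediate
14 | 3,6-dimethoxy-4,5-bis(methoxymethoxy)-2-(trimethylsilyl)phenyl trifluoromethanesulfonate | COCOc1c(OCOC)c(OC)c(OS(=O)(=O)C(F)(F)F)c([Si](C)(C)C)c1OC | intermediate
15 | methyl 3,5-dihydroxy-4-methoxybenzoate | COC(=O)c1cc(O)c(OC)c(O)c1 | starting material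
16 | methyl 3,5-bis(benzyloxy)-4-methoxybenzoate | COC(=O)c1cc(OCc2ccccc2)c(OC)c(OCc2ccccc2)c1 | intermediate
17 | methyl methoxyacetate | COCC(=O)OC | starting material
18 | methyl 3-[3,5-bis(benzyloxy)-4-methoxyphenyl]-2-methoxy-3-oxopropanoate (racemic) | COC(=O)C(OC)C(=O)c1cc(OCc2ccccc2)c(OC)c(OCc2ccccc2)c1 | intermediate
19 | methyl (E)-3-[3,5-bis(benzyloxy)-4-methoxyphenyl]-2,3-dimethoxyprop-2-enoate | CO/C(C(=O)OC)=C(/OC)c1cc(OCc2ccccc2)c(OC)c(OCc2ccccc2)c1 | intermediate
20 | (E)-3-[3,5-bis(benzyloxy)-4-methoxyphenyl]-2,3-dimethoxyprop-2-enoic acid | CO/C(C(=O)O)=C(/OC)c1cc(OCc2ccccc2)c(OC)c(OCc2ccccc2)c1 | intermediate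
21 | 3,6-dimethoxy-4,5-bis(methoxymethoxy)benzyne (not isolated) | COC1=C(OCOC)C(OCOC)=C(OC)C#C1 | intermediate
22 | 2-[(E)-3-(3,5-bis(benzyloxy)-4-methoxyphenyl)-2,3-dimethoxyprop-2-enoyloxy]-3,6-dimethoxy-4,5-bis(methoxymethoxy)phenyl anion, cesium counter-ion (not isolated) | CO/C(C(=O)Oc1[c-]c(OC)c(OCOC)c(OCOC)c1OC)=C(/OC)c1cc(OCc2ccccc2)c(OC)c(OCc2ccccc2)c1 | intermediate
23 | (E)-3-[3,5-bis(benzyloxy)-4-methoxyphenyl]-1-[2-hydroxy-3,6-dimethoxy-4,5-bis(methoxymethoxy)phenyl]-2,3-dimethoxyprop-2-en-1-one, formed as its cesium phenolate (not isolated) | CO/C(C(=O)c1c(O)c(OC)c(OCOC)c(OCOC)c1OC)=C(/OC)c1cc(OCc2ccccc2)c(OC)c(OCc2ccccc2)c1 | intermediate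
24 | 2-[3,5-bis(benzyloxy)-4-methoxyphenyl]-3,5,8-trimethoxy-6,7-bis(methoxymethoxy)-4H-chromen-4-one | COCOc1c(OCOC)c(OC)c2oc(-c3cc(OCc4ccccc4)c(OC)c(OCc4ccccc4)c3)c(OC)c(=O)c2c1OC | intermediate
25 | 2-[3,5-bis(benzyloxy)-4-methoxyphenyl]-6,7-dihydroxy-3,5,8-trimethoxy-4H-chromen-4-one | Oc1c(O)c(OC)c2oc(-c3cc(OCc4ccccc4)c(OC)c(OCc4ccccc4)c3)c(OC)c(=O)c2c1OC | intermediate
26 | 2-[3,5-bis(benzyloxy)-4-methoxyphenyl]-6-hydroxy-3,5,7,8-tetramethoxy-4H-chromen-4-one | Oc1c(OC)c(OC)c2oc(-c3cc(OCc4ccccc4)c(OC)c(OCc4ccccc4)c3)c(OC)c(=O)c2c1OC | intermediate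
27 | 5,6-dihydroxy-2-(3,5-dihydroxy-4-methoxyphenyl)-3,7,8-trimethoxy-4H-chromen-4-one | COc1c(O)cc(-c2oc3c(OC)c(OC)c(O)c(O)c3c(=O)c2OC)cc1O | target

**Step count and risks**

Total steps: 14. Longest linear sequence: 10 (steps 1–6, then 11–14); the acid branch (steps 7–10) joins at step 11.

Steps most likely to fail:

1. Step 11. The ortho aryl anion may be protonated before the acyl group migrates, stopping at simple O-arylation. The crowded, electron-rich aryne may also be consumed unproductively at 125 °C. Fallback without an aryne: setting out from bromophenol 10 and acid 20, Steglich esterification (EDC·HCl, DMAP, CH2Cl2) should give 2-bromo-3,6-dimethoxy-4,5-bis(methoxymethoxy)phenyl (E)-3-[3,5-bis(benzyloxy)-4-methoxyphenyl]-2,3-dimethoxyprop-2-enoate F1. Bromine–lithium exchange (n-BuLi, THF, −100 °C) then generates {2-[(E)-3-(3,5-bis(benzyloxy)-4-methoxyphenyl)-2,3-dimethoxyprop-2-enoyloxy]-3,6-dimethoxy-4,5-bis(methoxymethoxy)phenyl}lithium F2. This undergoes the known exchange-triggered anionic Fries 1,3-acyl shift to the lithium salt of 23. Warming, or K2CO3 in MeOH, closes ring C with loss of methoxide, and the route is rejoined at 24.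

2. Step 9. Alkylation may go to carbon rather than oxygen, giving the α-methyl keto ester. Fallback under acid control: setting out from 18, HC(OMe)3 with catalytic TsOH in MeOH at reflux should give the dimethyl ketal methyl 3-[3,5-bis(benzyloxy)-4-methoxyphenyl]-2,3,3-trimethoxypropanoate F3 (racemic). Continued heating with the acid while methanol is distilled off eliminates one methanol (ketalisation–elimination) and rejoins the route at 19. No carbon nucleophile is present in this sequence.

3. Step 14. The single Lewis-acid treatment may over-demethylate, at the 3-methoxy group or at methoxy groups next to boron-bound oxygens, or may transfer benzyl cations onto the electron-rich rings. Fallback separating the two events: setting out from 26, hydrogenolysis (H2, Pd/C, EtOAc/MeOH, rt) should give 2-(3,5-dihydroxy-4-methoxyphenyl)-6-hydroxy-3,5,7,8-tetramethoxy-4H-chromen-4-one F4. Chelation-controlled demethylation with AlCl3 in MeCN (rt to 50 °C, then aq. HCl) then cleaves only the 5-methyl ether and arrives at 27.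

**Further compounds**

F1 | step 11 | 2-bromo-3,6-dimethoxy-4,5-bis(methoxymethoxy)phenyl (E)-3-[3,5-bis(benzyloxy)-4-methoxyphenyl]-2,3-dimethoxyprop-2-enoate | CO/C(C(=O)Oc1c(Br)c(OC)c(OCOC)c(OCOC)c1OC)=C(/OC)c1cc(OCc2ccccc2)c(OC)c(OCc2ccccc2)c1
F2 | step 11 | {2-[(E)-3-(3,5-bis(benzyloxy)-4-methoxyphenyl)-2,3-dimethoxyprop-2-enoyloxy]-3,6-dimethoxy-4,5-bis(methoxymethoxy)phenyl}lithium | CO/C(C(=O)Oc1c([Li])c(OC)c(OCOC)c(OCOC)c1OC)=C(/OC)c1cc(OCc2ccccc2)c(OC)c(OCc2ccccc2)c1
F3 | step 9 | methyl 3-[3,5-bis(benzyloxy)-4-methoxyphenyl]-2,3,3-trimethoxypropanoate (racemic) | COC(=O)C(OC)C(OC)(OC)c1cc(OCc2ccccc2)c(OC)c(OCc2ccccc2)c1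
F4 | step 14 | 2-(3,5-dihydroxy-4-methoxyphenyl)-6-hydroxy-3,5,7,8-tetramethoxy-4H-chromen-4-one | Oc1c(OC)c(OC)c2oc(-c3cc(O)c(OC)c(O)c3)c(OC)c(=O)c2c1OC
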